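**Assumption:** the target has no stereocentre, so the only stereo-element to control is the Z exocyclic alkene. The presumed biosynthesis is taken to be O-acylation of the enol of a tyrosine-derived 1,3-diaryl-1,2-dione by a 4-hydroxybenzoylacetyl unit, then intramolecular Knoevenagel closure of the butenolide, with the bromines already on the aryl units.

## Retrosynthetic overview

1. Cadiolide A ⇐ its tri-O-methyl ether by one global ArOMe cleavage; all four bromines are bought in on the aryl building blocks.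
2. Key disconnection (lactone C2–O1 and C3=C4): the Z-enol of 1-(3,5-dibromo-4-methoxyphenyl)-3-(4-methoxyphenyl)propane-1,2-dione plus (3,5-dibromo-4-methoxybenzoyl)ketene. Enol O-acylation then intramolecular Knoevenagel; the Z-benzylidene is already present in the enol, so no late aldol is used.
3. Dione enol ⇐ trans-epoxy ketone (base isomerisation) ⇐ chalcone ⇐ 3,5-dibromo-4-methoxyacetophenone + 4-methoxybenzaldehyde.
4. Acylketene ⇐ aroyl Meldrum's acid ⇐ 3,5-dibromo-4-methoxybenzoic acid + Meldrum's acid.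
5. Ring order: the three benzene rings are purchased; the furanone ring is the only ring built, in the last C–C bond-forming step.

## Route

Step 1
Reactants: 1 1-(3,5-dibromo-4-hydroxyphenyl)ethanone
Product: 2 1-(3,5-dibromo-4-methoxyphenyl)ethanone
Conditions: MeI, K2CO3, DMF, rt to 40 °C
Reagents that add atoms: iodomethane, CI
Why: Williamson O-methylation; the acidic 2,6-dibromophenol is fully ionised by K2CO3, MeI is small enough for the hindered phenoxide, and the weak base leaves the ketone α-position alone.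

Step 2
Reactants: 2 1-(3,5-dibromo-4-methoxyphenyl)ethanone; 3 4-methoxybenzaldehyde
Product: 4 (E)-1-(3,5-dibromo-4-methoxyphenyl)-3-(4-methoxyphenyl)prop-2-en-1-one
Conditions: NaOH (aq), EtOH, rt
Reagents that add atoms: none
Why: Claisen–Schmidt crossed aldol condensation; only ketone 2 can enolise, aldehyde 3 cannot, and E1cB dehydration gives the conjugated, thermodynamically preferred E-enone.

Step 3
Reactants: 4 (E)-1-(3,5-dibromo-4-methoxyphenyl)-3-(4-methoxyphenyl)prop-2-en-1-one
Product: 5 rac-[(2R,3S)-3-(4-methoxyphenyl)oxiran-2-yl](3,5-dibromo-4-methoxyphenyl)methanone (trans)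
Conditions: 30% H2O2, NaOH (aq, cat.), MeOH–THF, 0 °C to rt
Reagents that add atoms: hydrogen peroxide, OO
Why: Weitz–Scheffer nucleophilic epoxidation (conjugate addition of hydroperoxide, then ring closure) gives the trans epoxide as a racemate, which is sufficient because both stereocentres are erased in step 4.

Step 4
Reactants: 5 rac-[(2R,3S)-3-(4-methoxyphenyl)oxiran-2-yl](3,5-dibromo-4-methoxyphenyl)methanone
Product: 6 (Z)-1-(3,5-dibromo-4-methoxyphenyl)-2-hydroxy-3-(4-methoxyphenyl)prop-2-en-1-one (enol form of the 1,2-dione)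
Conditions: KOt-Bu (1.2 equiv), t-BuOH–THF, 0 °C to rt; then 1 M HCl
Reagents that add atoms: none
Why: base-mediated α,β-epoxy ketone to 1,2-dione (diosphenol-type) isomerisation; deprotonation at the carbonyl-flanked epoxide C–H and E1cB-type cleavage of the benzylic C–O bond leave the oxygen on C2 as a conjugated enolate (which resists benzilic rearrangement), and protonation gives the thermodynamically preferred Z-enol with the aryl group trans to the aroyl group.

Step 5
Reactants: 7 3,5-dibromo-4-methoxybenzoic acid; 8 2,2-dimethyl-1,3-dioxane-4,6-dione (Meldrum's acid)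
Product: 9 5-[(3,5-dibromo-4-methoxyphenyl)(hydroxy)methylidene]-2,2-dimethyl-1,3-dioxane-4,6-dione
Conditions: DCC, DMAP, CH2Cl2, 0 °C to rt; filter, wash with aq. KHSO4
Reagents that add atoms: none
Why: carbodiimide/DMAP-mediated C-acylation of Meldrum's acid (Oikawa–Yonemitsu type) gives the enolised aroyl Meldrum's acid, a latent acylketene, and the aryl bromides and methyl ether are inert.

Step 6
Reactants: 6 (Z)-1-(3,5-dibromo-4-methoxyphenyl)-2-hydroxy-3-(4-methoxyphenyl)prop-2-en-1-one; 9 5-[(3,5-dibromo-4-methoxyphenyl)(hydroxy)methylidene]-2,2-dimethyl-1,3-dioxane-4,6-dione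
Product: 13 (Z)-3-(3,5-dibromo-4-methoxybenzoyl)-4-(3,5-dibromo-4-methoxyphenyl)-5-(4-methoxybenzylidene)furan-2(5H)-one, via acylketene 10 (not isolated), via enol ester 11 (not isolated), via aldol lactone 12 (not isolated)
Conditions: PhMe, 100 °C (−acetone, −CO2); then Et3N, rt to 50 °C
Reagents that add atoms: none
Why: Proposed new method: thermolysis of 9 (retro-[4+2], loss of acetone and CO2) gives acylketene 10, which adds the enol O–H of 6 to give enol β-keto ester 11 with the Z geometry retained; Et3N then enolises the β-keto ester, 5-exo-trig aldol addition onto the adjacent aryl ketone gives 12, and E1cB dehydration gives the fully conjugated butenolide, whose Z alkene is inherited from the Z-enol and is also the thermodynamic isomer (the E isomer clashes with the C4 aryl group); the closest known reaction type is acylketene trapping by α-hydroxy ketones followed by amine-promoted intramolecular Knoevenagel condensation to 3-acyl-4-aryl-furan-2(5H)-ones, here extended to the enol of a 1,2-dione so that the 5-ylidene is already in place.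

Step 7
Reactants: 13 (Z)-3-(3,5-dibromo-4-methoxybenzoyl)-4-(3,5-dibromo-4-methoxyphenyl)-5-(4-methoxybenzylidene)furan-2(5H)-one
Product: 14 cadiolide A, (Z)-3-(3,5-dibromo-4-hydroxybenzoyl)-4-(3,5-dibromo-4-hydroxyphenyl)-5-(4-hydroxybenzylidene)furan-2(5H)-one
Conditions: BBr3 (excess), CH2Cl2, −78 °C to rt; then H2O
Reagents that add atoms: none
Why: BBr3-mediated cleavage of the three aryl methyl ethers (Lewis acid activation, bromide SN2 at methyl, hydrolysis of the aryl borates on work-up), a deprotection that enol lactones, diaryl ketones, aryl bromides and the thermodynamically preferred Z-alkene withstand.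

## Compound list

1 | 1-(3,5-dibromo-4-hydroxyphenyl)ethanone | CC(=O)c1cc(Br)c(O)c(Br)c1 | starting material
2 | 1-(3,5-dibromo-4-methoxyphenyl)ethanone | COc1c(Br)cc(cc1Br)C(C)=O | intermediate
3 | 4-methoxybenzaldehyde | COc1ccc(C=O)cc1 | starting material
4 | (E)-1-(3,5-dibromo-4-methoxyphenyl)-3-(4-methoxyphenyl)prop-2-en-1-one | COc1ccc(/C=C/C(=O)c2cc(Br)c(OC)c(Br)c2)cc1 | intermediate
5 | rac-[(2R,3S)-3-(4-methoxyphenyl)oxiran-2-yl](3,5-dibromo-4-methoxyphenyl)methanone, trans, racemate (one enantiomer drawn) | O=C(c1cc(Br)c(OC)c(Br)c1)[C@@H]1O[C@H]1c1ccc(OC)cc1 | intermediate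
6 | (Z)-1-(3,5-dibromo-4-methoxyphenyl)-2-hydroxy-3-(4-methoxyphenyl)prop-2-en-1-one | COc1ccc(cc1)/C=C(\O)C(=O)c1cc(Br)c(OC)c(Br)c1 | intermediate
7 | 3,5-dibromo-4-methoxybenzoic acid | COc1c(Br)cc(cc1Br)C(=O)O | starting material
8 | 2,2-dimethyl-1,3-dioxane-4,6-dione (Meldrum's acid) | CC1(C)OC(=O)CC(=O)O1 | starting material
9 | 5-[(3,5-dibromo-4-methoxyphenyl)(hydroxy)methylidene]-2,2-dimethyl-1,3-dioxane-4,6-dione | CC1(C)OC(=O)C(=C(O)c2cc(Br)c(OC)c(Br)c2)C(=O)O1 | intermediate
10 | 3-(3,5-dibromo-4-methoxyphenyl)-3-oxoprop-1-en-1-one (aroylketene, formed in situ) | O=C=CC(=O)c1cc(Br)c(OC)c(Br)c1 | intermediate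
11 | (Z)-3-(3,5-dibromo-4-methoxyphenyl)-1-(4-methoxyphenyl)-3-oxoprop-1-en-2-yl 3-(3,5-dibromo-4-methoxyphenyl)-3-oxopropanoate (formed in situ) | COc1ccc(cc1)/C=C(\OC(=O)CC(=O)c1cc(Br)c(OC)c(Br)c1)C(=O)c1cc(Br)c(OC)c(Br)c1 | intermediate
12 | (Z)-3-(3,5-dibromo-4-methoxybenzoyl)-4-(3,5-dibromo-4-methoxyphenyl)-4-hydroxy-5-(4-methoxybenzylidene)dihydrofuran-2(3H)-one, racemic diastereomer mixture at C3/C4 (formed in situ) | COc1ccc(cc1)/C=C1\OC(=O)C(C(=O)c2cc(Br)c(OC)c(Br)c2)C1(O)c1cc(Br)c(OC)c(Br)c1 | intermediate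
13 | (Z)-3-(3,5-dibromo-4-methoxybenzoyl)-4-(3,5-dibromo-4-methoxyphenyl)-5-(4-methoxybenzylidene)furan-2(5H)-one (cadiolide A tri-O-methyl ether) | O=C1O/C(=C\c2ccc(OC)cc2)C(c2cc(Br)c(OC)c(Br)c2)=C1C(=O)c1cc(Br)c(OC)c(Br)c1 | intermediate
14 | cadiolide A, (Z)-3-(3,5-dibromo-4-hydroxybenzoyl)-4-(3,5-dibromo-4-hydroxyphenyl)-5-(4-hydroxybenzylidene)furan-2(5H)-one | O=C1O/C(=C\c2ccc(O)cc2)C(c2cc(Br)c(O)c(Br)c2)=C1C(=O)c1cc(Br)c(O)c(Br)c1 | target

## Step count and risks

Total step count: 7. Longest linear sequence: 6 (steps 1, 2, 3, 4, 6, 7 from compound 1); step 5 is a one-step side branch that joins at step 6.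

The three steps most likely to fail are steps 6, 4 and 5.

**Step 6.** The enol of 6 may trap acylketene 10 poorly, or enol ester 11 may transfer its acyl group instead of cyclising. The fallback builds the butenolide first and attaches the benzylidene last. It sets out from ketone 2: bromination with CuBr2 (EtOAc–CHCl3, reflux) gives 2-bromo-1-(3,5-dibromo-4-methoxyphenyl)ethanone F1. HCO2Na in aqueous EtOH at reflux then gives, by way of 2-(3,5-dibromo-4-methoxyphenyl)-2-oxoethyl formate F2, the hydroxy ketone 1-(3,5-dibromo-4-methoxyphenyl)-2-hydroxyethanone F3. Heating F3 with 9 in toluene (acylketene 10) gives 2-(3,5-dibromo-4-methoxyphenyl)-2-oxoethyl 3-(3,5-dibromo-4-methoxyphenyl)-3-oxopropanoate F4, which Et3N closes by intramolecular Knoevenagel condensation to 3-(3,5-dibromo-4-methoxybenzoyl)-4-(3,5-dibromo-4-methoxyphenyl)furan-2(5H)-one F5. Piperidine-mediated vinylogous aldol condensation of F5 with aldehyde 3 (MeOH, rt) gives the Z-benzylidene compound 13, where the route is rejoined before step 7.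

**Step 4.** The epoxy ketone may give benzilic-type rearrangement or aroyl migration instead of clean isomerisation. The fallback reaches the 1,2-dione by C–H oxidation instead. It sets out from chalcone 4: conjugate reduction (Zn, NH4Cl, EtOH–H2O, 80 °C) gives 1-(3,5-dibromo-4-methoxyphenyl)-3-(4-methoxyphenyl)propan-1-one F6. Riley oxidation of its ketone α-methylene (SeO2, dioxane–H2O, 100 °C) gives the 1,2-dione, isolated as its Z-enol 6, where the route is rejoined at step 6; epoxide 5 is then not needed.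

**Step 5.** Aroyl Meldrum's acids form less cleanly than alkanoyl ones, and 9 must be used without chromatography. The fallback uses a tert-butyl β-keto ester as the acylketene source. It sets out from acid 7: SOCl2 (cat. DMF, PhMe, 70 °C) gives 3,5-dibromo-4-methoxybenzoyl chloride F7. Claisen-type acylation of LiCH2CO2t-Bu (from tert-butyl acetate and LiN(i-Pr)2, THF, −78 °C) gives tert-butyl 3-(3,5-dibromo-4-methoxyphenyl)-3-oxopropanoate F8. Heating F8 with 6 in xylene at 135 °C expels tert-butanol and gives acylketene 10, where the route is rejoined within step 6.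

## Further compounds

F1 | step 6 | 2-bromo-1-(3,5-dibromo-4-methoxyphenyl)ethanone | COc1c(Br)cc(cc1Br)C(=O)CBr
F2 | step 6 | 2-(3,5-dibromo-4-methoxyphenyl)-2-oxoethyl formate | COc1c(Br)cc(cc1Br)C(=O)COC=O
F3 | step 6 | 1-(3,5-dibromo-4-methoxyphenyl)-2-hydroxyethanone | COc1c(Br)cc(cc1Br)C(=O)CO
F4 | step 6 | 2-(3,5-dibromo-4-methoxyphenyl)-2-oxoethyl 3-(3,5-dibromo-4-methoxyphenyl)-3-oxopropanoate | COc1c(Br)cc(cc1Br)C(=O)COC(=O)CC(=O)c1cc(Br)c(OC)c(Br)c1
F5 | step 6 | 3-(3,5-dibromo-4-methoxybenzoyl)-4-(3,5-dibromo-4-methoxyphenyl)furan-2(5H)-one | O=C1OCC(c2cc(Br)c(OC)c(Br)c2)=C1C(=O)c1cc(Br)c(OC)c(Br)c1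
F6 | step 4 | 1-(3,5-dibromo-4-methoxyphenyl)-3-(4-methoxyphenyl)propan-1-one | COc1ccc(CCC(=O)c2cc(Br)c(OC)c(Br)c2)cc1
F7 | step 5 | 3,5-dibromo-4-methoxybenzoyl chloride | COc1c(Br)cc(cc1Br)C(Cl)=O
F8 | step 5 | tert-butyl 3-(3,5-dibromo-4-methoxyphenyl)-3-oxopropanoate | COc1c(Br)cc(cc1Br)C(=O)CC(=O)OC(C)(C)C
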